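**Plan**
Cuts: three functional-group changes come first (O5–H to O5–Si, C8 prenyl to C8 allyl, C4=O to C4–OMe). Ring C is then opened at C3–C4 and O1–C2 in one retro-oxa-[4+2]. The C8–CH2 bond goes back to an O-allyl ether and the styrene C=C to an aldehyde.
Enabling feature: in ring C the run O1, C8a, C4a, C4 can be unmasked as the oxadiene of an ortho-quinone methide built on ring A. The C2–C3 edge together with ring B is 2,4,6-trimethoxystyrene, a strongly nucleophilic alkene.
Forward: rings A and B are bought. Ring A is dressed (O-demethylation, O-allylation, silylation, Claisen shift) and the ring B aldehyde is methylenated. Ring C is the only ring made, in the cycloaddition.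
Stereochemistry: a chiral phosphoric acid bound to the quinone methide sets C4, and the cis-selective closure relays this to C2. C4 is then erased by oxidation, leaving (2S).
Design: the chelation-directed demethylation is done on the achiral benzaldehyde. The end game (DDQ, metathesis, buffered fluoride) is neutral, because the C2–O1 bond next to ring B ionises easily.

Key step: step 6

Assumption: one enantiomer of TRIP is taken to expose the face of the quinone methide that leads to (4S) and, after cis closure, (2S). That enantiomer is meant in step 6.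

**Step 1**
Reactants: 1 2-hydroxy-4,6-dimethoxybenzaldehyde
Product: 2 2,6-dihydroxy-4-methoxybenzaldehyde
Conditions: AlCl3 (3 equiv), CH2Cl2, 0 °C to reflux; dilute aq HCl work-up
Reagents that add atoms: none
Why: Chelation-directed ortho-demethylation, in which aluminium held between the formyl oxygen and O6 activates only the flanking methyl ether towards chloride attack while the 4-OMe has no such chelate, and doing this on an achiral benzaldehyde spares the later flavanone any Lewis acid.

**Step 2**
Reactants: 2 2,6-dihydroxy-4-methoxybenzaldehyde; 3 allyl bromide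
Product: 4 2-(allyloxy)-6-hydroxy-4-methoxybenzaldehyde
Conditions: allyl bromide (1.0 equiv), K2CO3 (1.0 equiv), acetone, reflux
Reagents that add atoms: allyl bromide, C=CCBr
Why: Williamson ether synthesis on a symmetric diol with two equivalent OH groups, which should stop at the mono-ether because the remaining phenol is locked in a hydrogen bond to the formyl group and is far less nucleophilic.

**Step 3**
Reactants: 4 2-(allyloxy)-6-hydroxy-4-methoxybenzaldehyde; 5 tert-butyldimethylsilyl chloride
Product: 6 2-(allyloxy)-6-(tert-butyldimethylsilyloxy)-4-methoxybenzaldehyde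
Conditions: TBSCl, imidazole, DMF, rt
Reagents that add atoms: tert-butyldimethylsilyl chloride, CC(C)(C)[Si](C)(C)Cl
Why: Imidazole-promoted silylation of the only free phenol, which masks the future O5 so that a single phenol can later close ring C and which can be removed at the end with fluoride instead of acid or base.

**Step 4**
Reactants: 6 2-(allyloxy)-6-(tert-butyldimethylsilyloxy)-4-methoxybenzaldehyde
Product: 8 3-allyl-6-(tert-butyldimethylsilyloxy)-2-hydroxy-4-methoxybenzaldehyde, via Claisen dienone 7 (not isolated)
Conditions: 1,2-dichlorobenzene, 180 °C, sealed tube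
Reagents that add atoms: none
Why: Aromatic Claisen rearrangement ([3,3]-sigmatropic shift), in which only C3 of the two ortho positions bears hydrogen, so dienone 7 tautomerises to phenol 8 and the allyl group ends up next to the liberated OH with unambiguous regiochemistry.

**Step 5**
Reactants: 9 2,4,6-trimethoxybenzaldehyde; 10 methyltriphenylphosphonium bromide
Product: 11 2-ethenyl-1,3,5-trimethoxybenzene (2,4,6-trimethoxystyrene)
Conditions: MePPh3Br, KOtBu, THF, 0 °C to rt; chromatography on Et3N-deactivated silica
Reagents that add atoms: methyltriphenylphosphonium bromide, C[P+](c1ccccc1)(c1ccccc1)c1ccccc1.[Br-]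
Why: Wittig methylenation of a non-enolisable aromatic aldehyde with the non-stabilised ylide, with base-washed handling to protect the acid-sensitive styrene.

**Step 6**
Reactants: 8 3-allyl-6-(tert-butyldimethylsilyloxy)-2-hydroxy-4-methoxybenzaldehyde; 11 2,4,6-trimethoxystyrene; 12 trimethyl orthoformate
Product: 15 (2S,4S)-8-allyl-5-(tert-butyldimethylsilyloxy)-4,7-dimethoxy-2-(2,4,6-trimethoxyphenyl)chroman (2,4-cis), via dimethyl acetal 13 (not isolated), via ortho-quinone methide 14 (not isolated)
Conditions: TRIP [3,3'-bis(2,4,6-triisopropylphenyl)-1,1'-binaphthyl-2,2'-diyl hydrogen phosphate] (10 mol %, enantiomer chosen for the configuration of 15), HC(OMe)3 (2 equiv), 4 Å MS, toluene, rt; then −20 °C, 11 (1.5 equiv) by syringe pump; Et3N quench, Et3N-deactivated silica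
Reagents that add atoms: trimethyl orthoformate, COC(OC)OC
Why: Proposed new method: the phosphoric acid ionises the orthoformate, aldehyde 8 passes through dimethyl acetal 13, and loss of methanol, easy because ring A carries three oxygen donors, gives the 4-methoxy ortho-quinone methide 14 (O-protonated form: the aryl oxocarbenium ion), which stays bound to the chiral phosphate through the hydrogen bond at the future O1. The nucleophilic CH2 terminus of styrene 11 bonds to the exocyclic carbon (C3–C4) slightly ahead of the attack of the quinone-methide oxygen on the developing 2,4,6-trimethoxybenzylic cation (O1–C2), so ring C closes in one asynchronous inverse-electron-demand oxa-[4+2] cycloaddition, which in the stepwise limit is a 6-exo-trig capture of the cation by O1. The closest known reactions are the chiral Brønsted acid-catalysed [4+2] cycloadditions of ortho-quinone methides from 2-hydroxybenzylic alcohols with styrenes and the racemic Lewis acid-promoted salicylaldehyde/orthoformate/styrene annulation; new here is their merger, a C4-alkoxy quinone methide under chiral-anion control. C4 is fixed by the catalyst, whose 3,3'-aryl groups leave one face of bound 14 open, and C2 is relayed from C4 by a chair-like endo transition state that places OMe and ring B both pseudo-equatorial (2,4-cis); any trans isomer, which would carry the opposite C2 configuration, is removed by chromatography before C4 is erased. Regiochemistry follows from polarity matching (styrene CH2 to the electrophilic C4) and from the silyl ether on the other ortho oxygen (future O5), which leaves the oxygen next to the allyl group as the only one able to close the ring, while the monosubstituted allyl alkene is far less nucleophilic than 11. The weak acid, the low temperature, the slow addition of 11 and the Et3N quench serve to keep 11 from oligomerising and to keep C2–O1 and C4–OMe of 15 from ionising.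

**Step 7**
Reactants: 15 (2S,4S)-8-allyl-5-(tert-butyldimethylsilyloxy)-4,7-dimethoxy-2-(2,4,6-trimethoxyphenyl)chroman
Product: 17 (2S)-8-allyl-5-(tert-butyldimethylsilyloxy)-7-methoxy-2-(2,4,6-trimethoxyphenyl)chroman-4-one, via C4 hemiketal 16 (not isolated)
Conditions: DDQ (1.2 equiv), CH2Cl2/pH 7 phosphate buffer (10:1), 0 °C
Reagents that add atoms: water, O
Why: DDQ-mediated oxidative cleavage of an electron-rich benzylic ether (the reaction type of PMB ether removal and of C4 oxidation of 5,7-dioxygenated flavans), in which hydride leaves the pseudo-axial C4–H that is aligned with the ring A π system and assisted by OMe, water adds to give hemiketal 16 and methanol is lost, while C2–H lies in the plane of the di-ortho-substituted ring B and the allylic CH2 is twisted out of overlap by its two ortho neighbours, so C2 should stay untouched.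

**Step 8**
Reactants: 17 (2S)-8-allyl-5-(tert-butyldimethylsilyloxy)-7-methoxy-2-(2,4,6-trimethoxyphenyl)chroman-4-one; 18 2-methyl-2-butene
Product: 19 (2S)-5-(tert-butyldimethylsilyloxy)-7-methoxy-8-(3-methylbut-2-enyl)-2-(2,4,6-trimethoxyphenyl)chroman-4-one
Conditions: second-generation Grubbs catalyst RuCl2(=CHPh)(PCy3)(SIMes) (5 mol %), 2-methyl-2-butene/CH2Cl2 (1:1), 40 °C, sealed tube
Reagents that add atoms: 2-methyl-2-butene, CC=C(C)C
Why: Olefin cross-metathesis of the terminal alkene with excess 2-methyl-2-butene, the standard way of turning a C-allyl arene into a C-prenyl arene, run under neutral conditions that leave C2, the ketone and the silyl ether alone.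

**Step 9**
Reactants: 19 (2S)-5-(tert-butyldimethylsilyloxy)-7-methoxy-8-(3-methylbut-2-enyl)-2-(2,4,6-trimethoxyphenyl)chroman-4-one
Product: 20 (2S)-5-hydroxy-7-methoxy-8-(3-methylbut-2-enyl)-2-(2,4,6-trimethoxyphenyl)chroman-4-one (CNP0307910.1)
Conditions: Bu4NF/AcOH (1:1, 1.2 equiv), THF, 0 °C
Reagents that add atoms: none
Why: Fluoride-induced cleavage of an aryl silyl ether, fast because the phenoxide peri to the ketone is a good leaving group, with acetic acid buffering the medium so that enolate-mediated opening to the chalcone (retro-oxa-Michael), which would racemise C2, is not triggered.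

**Compound list**
1 | 2-hydroxy-4,6-dimethoxybenzaldehyde | O=Cc1c(O)cc(OC)cc1OC | starting material
2 | 2,6-dihydroxy-4-methoxybenzaldehyde | O=Cc1c(O)cc(OC)cc1O | intermediate
3 | allyl bromide | C=CCBr | starting material
4 | 2-(allyloxy)-6-hydroxy-4-methoxybenzaldehyde | O=Cc1c(O)cc(OC)cc1OCC=C | intermediate
5 | tert-butyldimethylsilyl chloride | CC(C)(C)[Si](C)(C)Cl | starting material
6 | 2-(allyloxy)-6-(tert-butyldimethylsilyloxy)-4-methoxybenzaldehyde | O=Cc1c(OCC=C)cc(OC)cc1O[Si](C)(C)C(C)(C)C | intermediate
7 | 5-allyl-2-(tert-butyldimethylsilyloxy)-4-methoxy-6-oxocyclohexa-1,3-diene-1-carbaldehyde (Claisen dienone, racemic) | O=CC1=C(O[Si](C)(C)C(C)(C)C)C=C(OC)C(CC=C)C1=O | intermediate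
8 | 3-allyl-6-(tert-butyldimethylsilyloxy)-2-hydroxy-4-methoxybenzaldehyde | O=Cc1c(O)c(CC=C)c(OC)cc1O[Si](C)(C)C(C)(C)C | intermediate
9 | 2,4,6-trimethoxybenzaldehyde | COc1cc(OC)c(C=O)c(OC)c1 | starting material
10 | methyltriphenylphosphonium bromide | C[P+](c1ccccc1)(c1ccccc1)c1ccccc1.[Br-] | starting material
11 | 2-ethenyl-1,3,5-trimethoxybenzene | C=Cc1c(OC)cc(OC)cc1OC | intermediate
12 | trimethyl orthoformate | COC(OC)OC | starting material
13 | 2-allyl-5-(tert-butyldimethylsilyloxy)-6-(dimethoxymethyl)-3-methoxyphenol | COC(OC)c1c(O)c(CC=C)c(OC)cc1O[Si](C)(C)C(C)(C)C | intermediate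
14 | 2-allyl-5-(tert-butyldimethylsilyloxy)-3-methoxy-6-(methoxymethylidene)cyclohexa-2,4-dien-1-one (alkene geometry not fixed) | COC=C1C(=O)C(CC=C)=C(OC)C=C1O[Si](C)(C)C(C)(C)C | intermediate
15 | (2S,4S)-8-allyl-5-(tert-butyldimethylsilyloxy)-4,7-dimethoxy-2-(2,4,6-trimethoxyphenyl)chroman | COc1cc(OC)c([C@@H]2C[C@H](OC)c3c(O[Si](C)(C)C(C)(C)C)cc(OC)c(CC=C)c3O2)c(OC)c1 | intermediate
16 | (2S)-8-allyl-5-(tert-butyldimethylsilyloxy)-4,7-dimethoxy-2-(2,4,6-trimethoxyphenyl)chroman-4-ol (hemiketal, C4 unassigned) | COc1cc(OC)c([C@@H]2CC(O)(OC)c3c(O[Si](C)(C)C(C)(C)C)cc(OC)c(CC=C)c3O2)c(OC)c1 | intermediate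
17 | (2S)-8-allyl-5-(tert-butyldimethylsilyloxy)-7-methoxy-2-(2,4,6-trimethoxyphenyl)chroman-4-one | COc1cc(OC)c([C@@H]2CC(=O)c3c(O[Si](C)(C)C(C)(C)C)cc(OC)c(CC=C)c3O2)c(OC)c1 | intermediate
18 | 2-methyl-2-butene | CC=C(C)C | starting material
19 | (2S)-5-(tert-butyldimethylsilyloxy)-7-methoxy-8-(3-methylbut-2-enyl)-2-(2,4,6-trimethoxyphenyl)chroman-4-one | COc1cc(OC)c([C@@H]2CC(=O)c3c(O[Si](C)(C)C(C)(C)C)cc(OC)c(CC=C(C)C)c3O2)c(OC)c1 | intermediate
20 | (2S)-5-hydroxy-7-methoxy-8-(3-methylbut-2-enyl)-2-(2,4,6-trimethoxyphenyl)chroman-4-one | COc1cc(OC)c([C@@H]2CC(=O)c3c(O)cc(OC)c(CC=C(C)C)c3O2)c(OC)c1 | target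

Total step count: 9. Longest linear sequence: 8 (steps 1, 2, 3, 4, 6, 7, 8, 9).

**Steps most likely to fail**

**Step 6.**
- What may go wrong:
  - Facial discrimination may be weak, because the styrene offers the catalyst no hydrogen-bond handle.
  - The acid may oligomerise the styrene, or the styrene may react through ring B in a Friedel–Crafts sense.
  - Reversible ionisation may blur the C2/C4 relationship.
- Fallback (known chemistry; chirality from a kinetic resolution instead of the cycloaddition): from 8, 11 and 12 the annulation is run with Sc(OTf)3 (5 mol %) in CH2Cl2 at 0 °C. This is the established racemic salicylaldehyde/orthoformate/styrene chroman synthesis, and it should give the racemic 4-methoxychroman F1. DDQ in wet CH2Cl2 takes it through the racemic hemiketal F2 to the racemic flavanone F3. A Noyori-type asymmetric transfer hydrogenation follows, with RuCl(p-cymene)(TsDPEN) and HCO2H/Et3N, stopped near half conversion. The ligand antipode is chosen so that the (2R)-ketone is consumed and becomes the cis-flavan-4-ol F4. The (2S)-ketone is left behind, is separated by chromatography, and is compound 17, where the route resumes.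

**Step 7.**
- What may go wrong:
  - Hydride may be abstracted at the doubly activated allylic-benzylic methylene or at C2–H.
  - Over-oxidation may occur.
  - Ring C may open transiently in the C4 oxocarbenium ion, with loss of configurational purity.
- Fallback (solvolysis followed by alcohol oxidation in place of hydride abstraction): from 15, PPTS in THF/H2O at rt exchanges the very labile C4 methoxy group for hydroxyl by SN1 solvolysis. This gives the (2S)-flavan-4-ol F5 as a mixture of C4 epimers. Dess–Martin periodinane buffered with NaHCO3 in CH2Cl2 then oxidises both epimers to 17.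

**Step 4.**
- What may go wrong:
  - The silyl group may be lost thermally or transferred between molecules to the newly freed phenol.
  - Some para migration may occur after ipso attack at C1.
- Fallback (regiochemistry from steric differentiation instead of from the order of events): from 4, the Claisen rearrangement is run on the free phenol (1,2-dichlorobenzene, 180 °C). It passes through the hydroxy dienone F6 to 3-allyl-2,6-dihydroxy-4-methoxybenzaldehyde F7. One equivalent of TBSCl 5 with imidazole in CH2Cl2 at 0 °C then silylates the less hindered O6, whose only other ring neighbour is H5, whereas O2 is flanked by the allyl group. This gives 8.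

**Further compounds**
F1 | step 6 | racemic 2,4-cis-8-allyl-5-(tert-butyldimethylsilyloxy)-4,7-dimethoxy-2-(2,4,6-trimethoxyphenyl)chroman | COc1cc(OC)c(C2CC(OC)c3c(O[Si](C)(C)C(C)(C)C)cc(OC)c(CC=C)c3O2)c(OC)c1
F2 | step 6 | racemic 8-allyl-5-(tert-butyldimethylsilyloxy)-4,7-dimethoxy-2-(2,4,6-trimethoxyphenyl)chroman-4-ol (hemiketal) | COc1cc(OC)c(C2CC(O)(OC)c3c(O[Si](C)(C)C(C)(C)C)cc(OC)c(CC=C)c3O2)c(OC)c1
F3 | step 6 | racemic 8-allyl-5-(tert-butyldimethylsilyloxy)-7-methoxy-2-(2,4,6-trimethoxyphenyl)chroman-4-one | COc1cc(OC)c(C2CC(=O)c3c(O[Si](C)(C)C(C)(C)C)cc(OC)c(CC=C)c3O2)c(OC)c1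
F4 | step 6 | (2R,4R)-8-allyl-5-(tert-butyldimethylsilyloxy)-7-methoxy-2-(2,4,6-trimethoxyphenyl)chroman-4-ol | COc1cc(OC)c([C@H]2C[C@@H](O)c3c(O[Si](C)(C)C(C)(C)C)cc(OC)c(CC=C)c3O2)c(OC)c1
F5 | step 7 | (2S)-8-allyl-5-(tert-butyldimethylsilyloxy)-7-methoxy-2-(2,4,6-trimethoxyphenyl)chroman-4-ol (C4 epimers) | COc1cc(OC)c([C@@H]2CC(O)c3c(O[Si](C)(C)C(C)(C)C)cc(OC)c(CC=C)c3O2)c(OC)c1
F6 | step 4 | 5-allyl-2-hydroxy-4-methoxy-6-oxocyclohexa-1,3-diene-1-carbaldehyde (racemic dienone) | O=CC1=C(O)C=C(OC)C(CC=C)C1=O
F7 | step 4 | 3-allyl-2,6-dihydroxy-4-methoxybenzaldehyde | O=Cc1c(O)c(CC=C)c(OC)cc1O
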